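The C6 oxygen flanks the C1–C5 ring-fusion bond, so the cyclopentane (C1–C5) and the cycloheptene (C5–C10, C1) are disconnected together to a Wieland–Miescher-derived decalin in which C1 is still bonded to C6. One alkoxide-driven 1,2-shift of C1 from C6 to C5 contracts ring A, expands ring B, makes C6 a ketone and sets C5. As C5 is inverted, the trans fusion requires a cis-fused decalin carrying 6β-OH, 5β-OMs, a C4 dioxolane, the 10α-silyl ether and the C8=C9 alkene. Numbering follows the target: C1 methyl-bearing fusion carbon, C4 isopropyl carbinol, C5 fusion CH, C6 acyloxy carbon, C10 free carbinol.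

Key step: step 12

Remark: β is the face of the C1 methyl group and the decalins keep the target atom labels (ring A = C1–C6, ring B = C6–C10 plus C1, fusion bond C1–C6); since the shift needs C5–O antiperiplanar to C1–C6 and inverts C5, only the cis-fused 5β-sulfonyloxy-6β-ol gives the trans-fused (5α-H) ketone, whereas a trans-fused 5α,6α-diol monosulfonate would give the cis-fused ketone and its 5β epimer an epoxide.

Step 1
Reactants: 1 2-methylcyclohexane-1,3-dione; 2 methyl vinyl ketone
Product: 5 (S)-Wieland–Miescher ketone, via triketone 3 (not isolated), via bicyclic ketol 4 (not isolated)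
Conditions: L-proline (cat.), DMSO, 35 °C; low-temperature recrystallisation
Reagents that add atoms: none
Why: Proline-catalysed Robinson annulation (Michael addition, then Hajos–Parrish–Eder–Sauer–Wiechert aldol condensation), in which the L-proline enamine attacks one of the two enantiotopic ring carbonyls and so fixes the quaternary C1 as (S), with crystallisation expected to raise the enantiomeric purity.

Step 2
Reactants: 5 (S)-Wieland–Miescher ketone
Product: 6 5β,6β-epoxy-1-methyldecalin-4,10-dione
Conditions: H2O2 (30 % aq.), NaOH (cat.), MeOH, 0 °C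
Reagents that add atoms: hydrogen peroxide, OO
Why: Weitz–Scheffer nucleophilic epoxidation acts only on the enone, and hydroperoxide should add axially to C6 on the face of the angular methyl (the cis-decalin trajectory usual for nucleophiles on 10-methyloctalones), so both epoxide C–O bonds are β.

Step 3
Reactants: 6 5β,6β-epoxy-1-methyldecalin-4,10-dione
Product: 7 cis-fused 6β-hydroxy-1-methyldecal-4-en-10-one
Conditions: N2H4·H2O, AcOH (cat.), MeOH, 0 °C to rt
Reagents that add atoms: none
Why: Wharton transposition, in which the hydrazone of the unhindered epoxy ketone collapses with loss of N2 to the C4=C5 alkene and the tertiary C6 alcohol, whose untouched C–O bond stays β (cis to the methyl), while the neopentylic C10 ketone condenses much more slowly.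

Step 4
Reactants: 7 cis-fused 6β-hydroxy-1-methyldecal-4-en-10-one
Product: 9 6β-triethylsilyloxy-1-methyldecala-4,8-dien-10-one, via bis-silyl enol ether 8 (not isolated)
Conditions: TESOTf, Et3N, CH2Cl2, 0 °C; then Pd(OAc)2, MeCN, rt
Reagents that add atoms: triethylsilyl trifluoromethanesulfonate, CC[Si](CC)(CC)OS(=O)(=O)C(F)(F)F
Why: Soft enolisation gives the only possible enol ether of the C10 ketone (towards C9) and caps the tertiary alcohol, which blocks retro-aldol cleavage, and Saegusa–Ito oxidation with divalent palladium acetate then gives the C8=C9 enone.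

Step 5
Reactants: 9 6β-triethylsilyloxy-1-methyldecala-4,8-dien-10-one
Product: 12 6β-hydroxy-1,8-dimethyldecala-4,8-dien-10-one, via silyl enol ether 10 (not isolated), via silylated enone 11 (not isolated)
Conditions: Me2CuLi, TMSCl, THF, −78 °C; then Pd(OAc)2, MeCN, rt; then HF·pyridine, THF, 0 °C
Reagents that add atoms: lithium dimethylcuprate, [Li+].C[Cu-]C
Why: Cuprate 1,4-addition puts the methyl group on C8 (its transient configuration is erased), a second Saegusa–Ito oxidation returns the enone as C8(Me)=C9, and fluoride frees the tertiary alcohol without base.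

Step 6
Reactants: 12 6β-hydroxy-1,8-dimethyldecala-4,8-dien-10-one
Product: 13 1,8-dimethyldecala-4,8-diene-6β,10α-diol
Conditions: Me4NBH(OAc)3, MeCN–AcOH, −35 to −20 °C
Reagents that add atoms: none
Why: Evans–Saksena hydroxyl-directed reduction, in which the acetoxyborohydride bound to the 6β-oxygen delivers hydride to the β face of the C10 carbonyl, so the new hydroxyl is α (1,3-anti, trans to the C1 methyl), the epimer that free hydride attacking anti to the methyl would not give, and the enone alkene is left alone.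

Step 7
Reactants: 13 1,8-dimethyldecala-4,8-diene-6β,10α-diol
Product: 14 10α-(tert-butyldimethylsilyloxy)-1,8-dimethyldecala-4,8-dien-6β-ol
Conditions: TBSCl, imidazole, DMAP (cat.), DMF, 40 °C
Reagents that add atoms: tert-butyldimethylsilyl chloride, CC(C)(C)[Si](C)(C)Cl
Why: Silylation with the chloride takes the secondary allylic C10 hydroxyl and leaves the tertiary ring-fusion hydroxyl free, which also removes the only hydroxyl that could steer osmium to the C8=C9 alkene.

Step 8
Reactants: 14 10α-(tert-butyldimethylsilyloxy)-1,8-dimethyldecala-4,8-dien-6β-ol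
Product: 16 10α-(tert-butyldimethylsilyloxy)-1,8-dimethyldecal-8-ene-4β,5β,6β-triol, via osmate ester 15 (not isolated)
Conditions: OsO4, TMEDA, CH2Cl2, −78 °C; then aq. Na2SO3, THF, 60 °C
Reagents that add atoms: osmium tetroxide, O=[Os](=O)(=O)=O
Why: Hydrogen-bond-directed dihydroxylation with the OsO4·TMEDA complex, in which the tertiary allylic 6β-hydroxyl delivers the reagent to its own face of the cis-disubstituted C4=C5 alkene, setting the C5 (and C4) oxygen β, syn to the C1 methyl, faster than the undirected and more hindered C8=C9 alkene reacts.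

Step 9
Reactants: 16 10α-(tert-butyldimethylsilyloxy)-1,8-dimethyldecal-8-ene-4β,5β,6β-triol
Product: 17 10α-(tert-butyldimethylsilyloxy)-5β,6β-dihydroxy-1,8-dimethyldecal-8-en-4-one
Conditions: IBX, DMSO, rt
Reagents that add atoms: none
Why: IBX oxidation of the less hindered secondary alcohol, since C4–OH has a methylene neighbour whereas C5–OH is flanked by the quaternary carbinol C6, and IBX turns 1,2-diols into α-ketols without C–C cleavage.

Step 10
Reactants: 17 10α-(tert-butyldimethylsilyloxy)-5β,6β-dihydroxy-1,8-dimethyldecal-8-en-4-one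
Product: 18 4,4-ethylenedioxy-10α-(tert-butyldimethylsilyloxy)-1,8-dimethyldecal-8-ene-5β,6β-diol
Conditions: 2-ethyl-2-methyl-1,3-dioxolane, p-TsOH (cat.), rt
Reagents that add atoms: 2-ethyl-2-methyl-1,3-dioxolane, CCC1(C)OCCO1
Why: Acid-catalysed exchange dioxolanation (transketalisation) of the only carbonyl group at room temperature, mild enough that the α-ketol should neither enolise at C5 nor lose the tertiary hydroxyl.

Step 11
Reactants: 18 4,4-ethylenedioxy-10α-(tert-butyldimethylsilyloxy)-1,8-dimethyldecal-8-ene-5β,6β-diol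
Product: 19 cis-fused 4,4-ethylenedioxy-6β-hydroxy-5β-mesyloxy-10α-(tert-butyldimethylsilyloxy)-1,8-dimethyldecal-8-ene
Conditions: MsCl, Et3N, CH2Cl2, −10 °C
Reagents that add atoms: methanesulfonyl chloride, CS(=O)(=O)Cl
Why: Mesylation through sulfene reaches the hindered secondary C5 hydroxyl and leaves the tertiary C6 hydroxyl free, and the cis arrangement of the two oxygens excludes epoxide formation.

Step 12
Reactants: 19 cis-fused 4,4-ethylenedioxy-6β-hydroxy-5β-mesyloxy-10α-(tert-butyldimethylsilyloxy)-1,8-dimethyldecal-8-ene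
Product: 20 trans-fused (5α-H) 4,4-ethylenedioxy-10α-(tert-butyldimethylsilyloxy)-1,8-dimethylhydroazul-8-en-6-one
Conditions: KOtBu (1.05 equiv), t-BuOH–THF, 0 °C to rt; pH 7 buffer
Reagents that add atoms: none
Why: The potassium 6-alkoxide pushes while the C1–C6 bond, antiperiplanar to the equatorial C5–OMs bond, slides to C5 as mesylate leaves, a concerted, stereospecific 1,2-shift whose closest known relative is the base-induced pinacol-type (semipinacol) rearrangement of decalin cis-diol monosulfonates to hydroazulenones. The five-membered ring (C1–C5) arises by contraction of ring A (C6 is extruded from it) and the seven-membered ring (C5–C10, C1) by one-carbon expansion of ring B (C5 is inserted into the C1–C6 bond), so neither is a cyclisation. The one new stereocentre, C5, is inverted, so the 5β-sulfonate fixed in step 8 translates into 5α-H, trans to the C1 methyl, and C1 migrates with retention. The selectivity needed is C1 over the allylic C7 as migrating carbon: in the cis-fused chair with O6 axial and the mesylate equatorial only C1–C6 is aligned, and the alternative chair that would align C6–C7 pays a 1,3-diaxial methyl/mesylate interaction and loses the potassium bridge between O6 and the syn-axial dioxolane oxygen. Cis alkoxide and sulfonate cannot close an epoxide, C4 and C6 carry no hydrogen for elimination, and the trans 1,3-relation of O6 and O10 on ring B keeps the silyl group from moving to the alkoxide. The base is consumed as the shift proceeds, so the β,γ-unsaturated ketone is not left in alkoxide and is reduced at once.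

Step 13
Reactants: 20 trans-fused (5α-H) 4,4-ethylenedioxy-10α-(tert-butyldimethylsilyloxy)-1,8-dimethylhydroazul-8-en-6-one
Product: 21 4,4-ethylenedioxy-10α-(tert-butyldimethylsilyloxy)-1,8-dimethylhydroazul-8-en-6α-ol
Conditions: Li, NH3 (l), THF, EtOH, −78 °C; then NH4Cl
Reagents that add atoms: none
Why: Dissolving-metal reduction is under thermodynamic control and should give the equatorial 6α-alcohol (hydroxyl cis to 5-H), whereas hydride would be pushed to the α face by the 1,3-related C1 methyl and give the axial epimer; alkene, silyl ether and dioxolane are inert and the crude ketone is used at once to forestall conjugation.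

Step 14
Reactants: 21 4,4-ethylenedioxy-10α-(tert-butyldimethylsilyloxy)-1,8-dimethylhydroazul-8-en-6α-ol
Product: 22 6α-hydroxy-10α-(tert-butyldimethylsilyloxy)-1,8-dimethylhydroazul-8-en-4-one
Conditions: PPTS, acetone–H2O, 50 °C
Reagents that add atoms: water, O
Why: Mild acid hydrolysis of the dioxolane, weak enough to leave the hindered silyl ether in place and to keep enolisation at C5 (loss of the trans fusion) and β-elimination of the 6-hydroxyl slow.

Step 15
Reactants: 22 6α-hydroxy-10α-(tert-butyldimethylsilyloxy)-1,8-dimethylhydroazul-8-en-4-one; 23 isopropylmagnesium chloride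
Product: 24 4α-isopropyl-10α-(tert-butyldimethylsilyloxy)-1,8-dimethylhydroazul-8-ene-4β,6α-diol
Conditions: iPrMgCl, CeCl3, THF, −78 to 0 °C
Reagents that add atoms: isopropylmagnesium chloride (23), CC(C)[Mg]Cl
Why: CeCl3-mediated (organocerium) 1,2-addition, the first equivalent deprotonating the 6-hydroxyl, avoids enolisation and reduction of the hindered cyclopentanone, and the nucleophile enters from the α face, away from the C1 methyl and the C5–C6 bond, giving the 4β-hydroxy-4α-isopropyl carbinol.

Step 16
Reactants: 24 4α-isopropyl-10α-(tert-butyldimethylsilyloxy)-1,8-dimethylhydroazul-8-ene-4β,6α-diol; 25 4-methoxybenzoyl chloride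
Product: 26 6α-(4-methoxybenzoyloxy)-4α-isopropyl-10α-(tert-butyldimethylsilyloxy)-1,8-dimethylhydroazul-8-en-4β-ol
Conditions: DMAP, Et3N, CH2Cl2, rt to 40 °C
Reagents that add atoms: 4-methoxybenzoyl chloride (25), COc1ccc(C(Cl)=O)cc1
Why: DMAP-catalysed acylation of the single secondary hydroxyl, since the tertiary C4 hydroxyl is unreactive and C10 is still silylated.

Step 17
Reactants: 26 6α-(4-methoxybenzoyloxy)-4α-isopropyl-10α-(tert-butyldimethylsilyloxy)-1,8-dimethylhydroazul-8-en-4β-ol
Product: 27 CNP0211568.1 (4β,10α-dihydroxy-4α-isopropyl-1,8-dimethylhydroazul-8-en-6α-yl 4-methoxybenzoate)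
Conditions: HF·pyridine, pyridine, THF, 0 °C to rt
Reagents that add atoms: none
Why: Fluoride-driven Si–O cleavage under buffered HF·pyridine frees the C10 hydroxyl without acyl migration, ester cleavage or ionisation of the allylic alcohol.

Compound list
1 | 2-methylcyclohexane-1,3-dione | CC1C(=O)CCCC1=O | starting material
2 | methyl vinyl ketone (but-3-en-2-one) | CC(=O)C=C | starting material
3 | 2-methyl-2-(3-oxobutyl)cyclohexane-1,3-dione | CC(=O)CCC1(C)C(=O)CCCC1=O | intermediate (not isolated)
4 | cis-fused ketol, 6β-hydroxy-1-methyldecalin-4,10-dione | O[C@]12CCCC(=O)[C@@]1(C)CCC(=O)C2 | intermediate (not isolated)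
5 | (S)-Wieland–Miescher ketone, (S)-8a-methyl-3,4,8,8a-tetrahydronaphthalene-1,6(2H,7H)-dione | O=C1CCCC2=CC(=O)CC[C@]12C | intermediate
6 | 5β,6β-epoxy-1-methyldecalin-4,10-dione (epoxide cis to the methyl) | O=C1CCC[C@@]2(O3)[C@]1(C)CCC(=O)[C@@H]23 | intermediate
7 | cis-fused 6β-hydroxy-1-methyldecal-4-en-10-one | O[C@]12CCCC(=O)[C@@]1(C)CCC=C2 | intermediate
8 | 6β,10-bis(triethylsilyloxy)-1-methyldecala-4,9-diene | CC[Si](CC)(CC)O[C@]12CCC=C(O[Si](CC)(CC)CC)[C@@]1(C)CCC=C2 | intermediate (not isolated)
9 | 6β-triethylsilyloxy-1-methyldecala-4,8-dien-10-one | CC[Si](CC)(CC)O[C@]12CC=CC(=O)[C@@]1(C)CCC=C2 | intermediate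
10 | 6β-triethylsilyloxy-10-trimethylsilyloxy-1,8-dimethyldecala-4,9-diene (C8 epimers) | CC[Si](CC)(CC)O[C@]12CC(C)C=C(O[Si](C)(C)C)[C@@]1(C)CCC=C2 | intermediate (not isolated)
11 | 6β-triethylsilyloxy-1,8-dimethyldecala-4,8-dien-10-one | CC[Si](CC)(CC)O[C@]12CC(C)=CC(=O)[C@@]1(C)CCC=C2 | intermediate (not isolated)
12 | 6β-hydroxy-1,8-dimethyldecala-4,8-dien-10-one | O[C@]12CC(C)=CC(=O)[C@@]1(C)CCC=C2 | intermediate
13 | 1,8-dimethyldecala-4,8-diene-6β,10α-diol | O[C@]12CC(C)=C[C@@H](O)[C@@]1(C)CCC=C2 | intermediate
14 | 10α-(tert-butyldimethylsilyloxy)-1,8-dimethyldecala-4,8-dien-6β-ol | O[C@]12CC(C)=C[C@@H](O[Si](C)(C)C(C)(C)C)[C@@]1(C)CCC=C2 | intermediate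
15 | cyclic 4β,5β-osmate ester of 14 (hexavalent osmium, TMEDA chelate) | CN(C)CCN(C)C.O[C@]12CC(C)=C[C@@H](O[Si](C)(C)C(C)(C)C)[C@@]1(C)CC[C@@H]3O[Os](=O)(=O)O[C@H]23 | intermediate (not isolated)
16 | 10α-(tert-butyldimethylsilyloxy)-1,8-dimethyldecal-8-ene-4β,5β,6β-triol | O[C@]12CC(C)=C[C@@H](O[Si](C)(C)C(C)(C)C)[C@@]1(C)CC[C@H](O)[C@@H]2O | intermediate
17 | 10α-(tert-butyldimethylsilyloxy)-5β,6β-dihydroxy-1,8-dimethyldecal-8-en-4-one | O[C@]12CC(C)=C[C@@H](O[Si](C)(C)C(C)(C)C)[C@@]1(C)CCC(=O)[C@@H]2O | intermediate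
18 | 4,4-ethylenedioxy-10α-(tert-butyldimethylsilyloxy)-1,8-dimethyldecal-8-ene-5β,6β-diol | O[C@]12CC(C)=C[C@@H](O[Si](C)(C)C(C)(C)C)[C@@]1(C)CCC3(OCCO3)[C@@H]2O | intermediate
19 | cis-fused 4,4-ethylenedioxy-6β-hydroxy-5β-mesyloxy-10α-(tert-butyldimethylsilyloxy)-1,8-dimethyldecal-8-ene (key-step precursor) | O[C@]12CC(C)=C[C@@H](O[Si](C)(C)C(C)(C)C)[C@@]1(C)CCC3(OCCO3)[C@@H]2OS(C)(=O)=O | intermediate
20 | trans-fused (5α-H) 4,4-ethylenedioxy-10α-(tert-butyldimethylsilyloxy)-1,8-dimethylhydroazul-8-en-6-one (key-step product) | O=C2CC(C)=C[C@@H](O[Si](C)(C)C(C)(C)C)[C@@]3(C)CCC4(OCCO4)[C@H]23 | intermediate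
21 | 4,4-ethylenedioxy-10α-(tert-butyldimethylsilyloxy)-1,8-dimethylhydroazul-8-en-6α-ol | O[C@H]2CC(C)=C[C@@H](O[Si](C)(C)C(C)(C)C)[C@@]3(C)CCC4(OCCO4)[C@H]23 | intermediate
22 | 6α-hydroxy-10α-(tert-butyldimethylsilyloxy)-1,8-dimethylhydroazul-8-en-4-one | O[C@H]2CC(C)=C[C@@H](O[Si](C)(C)C(C)(C)C)[C@@]3(C)CCC(=O)[C@H]23 | intermediate
23 | isopropylmagnesium chloride | CC(C)[Mg]Cl | starting material
24 | 4α-isopropyl-10α-(tert-butyldimethylsilyloxy)-1,8-dimethylhydroazul-8-ene-4β,6α-diol | O[C@H]2CC(C)=C[C@@H](O[Si](C)(C)C(C)(C)C)[C@@]3(C)CC[C@@](O)(C(C)C)[C@H]23 | intermediate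
25 | 4-methoxybenzoyl chloride | COc1ccc(C(Cl)=O)cc1 | starting material
26 | 6α-(4-methoxybenzoyloxy)-4α-isopropyl-10α-(tert-butyldimethylsilyloxy)-1,8-dimethylhydroazul-8-en-4β-ol | COc1ccc(C(=O)O[C@H]2CC(C)=C[C@@H](O[Si](C)(C)C(C)(C)C)[C@@]3(C)CC[C@@](O)(C(C)C)[C@H]23)cc1 | intermediate
27 | CNP0211568.1 | COc1ccc(C(=O)O[C@H]2CC(C)=C[C@@H](O)[C@@]3(C)CC[C@@](O)(C(C)C)[C@H]23)cc1 | target

Total step count: 17. Longest linear sequence: 17 steps (from 1 and 2; the route is fully linear).

Steps most likely to fail

Step 12 (key step). The shift may run in part through the other chair of the cis-decalin, in which the allylic C6–C7 bond is the one aligned with the leaving group (ring-B bond migration to a bridged ketone), and any alkoxide left over may move the C8=C9 double bond into conjugation or epimerise C5. The fallback sets out from 19 and comes back at 20, and replaces the anionic trigger by a Lewis-acid push–pull shift. Treatment of 19 with Et3AlIn CH2Cl2 at −78 °C should release ethane and give the diethylaluminium 6-alkoxide F1. In it aluminium bridges O6 and the syn-axial dioxolane oxygen, which holds ring A in the chair that aligns C1–C6 with C5–OMs, while coordination labilises the sulfonate. This is the organoaluminium-promoted pinacol-type rearrangement of β-mesyloxy alcohols. Work-up with aqueous potassium sodium tartrate should give 20 without contact with base.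

Step 9. The oxidant may fail to discriminate the two secondary hydroxyls or may over-oxidise the ketol. The fallback sets out from 14 and comes back at 17, and replaces reagent selectivity by a protecting-group logic. Hydroxyl-directed epoxidation of 14 with VO(acac)2 and t-BuOOH should give the syn 4β,5β-epoxy-6β-ol F2. Dilute HClO4 in aqueous THF opens the epoxide at C4, the carbon remote from the carbinol, to the 4α,5β,6β-triol F3, in which the C5–O bond is untouched. Only the 5β,6β pair is cis, so 2,2-dimethoxypropane with PPTS should give the 5,6-acetonide F4 with one free hydroxyl at C4. Dess–Martin oxidation gives the acetonide ketone F5, and aqueous acetic acid removes the acetonide to return to 17.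

Step 13. Incomplete thermodynamic control (protonation of the ketyl from the less hindered face) would leave the axial 6β-alcohol, and the β,γ-enone may isomerise before it is reduced. The fallback sets out from 20 and comes back at 24, and sets C6 by intramolecular hydride delivery. NaBH4 reduces 20 to the 6β-alcohol F6 (either epimer is usable). PPTS in aqueous acetone gives the 6β-hydroxy 4-ketone F7, and isopropylcerium addition as in step 15 gives the 4β,6β-diol F8. Dess–Martin oxidation of the only secondary hydroxyl gives the 4β-hydroxy 6-ketone F9. Me4NBH(OAc)3 then delivers hydride from the 4β-oxygen to the β face of C6 (Evans–Saksena 1,3-anti reduction) and gives the 6α-alcohol 24.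

Further compounds
F1 | step 12 | diethylaluminium 6β-alkoxide of mesylate 19 | CC[Al](CC)O[C@]12CC(C)=C[C@@H](O[Si](C)(C)C(C)(C)C)[C@@]1(C)CCC3(OCCO3)[C@@H]2OS(C)(=O)=O
F2 | step 9 | 4β,5β-epoxy-10α-(tert-butyldimethylsilyloxy)-1,8-dimethyldecal-8-en-6β-ol | O[C@]12CC(C)=C[C@@H](O[Si](C)(C)C(C)(C)C)[C@@]1(C)CC[C@@H]3O[C@H]23
F3 | step 9 | 10α-(tert-butyldimethylsilyloxy)-1,8-dimethyldecal-8-ene-4α,5β,6β-triol | O[C@]12CC(C)=C[C@@H](O[Si](C)(C)C(C)(C)C)[C@@]1(C)CC[C@@H](O)[C@@H]2O
F4 | step 9 | 5β,6β-O-isopropylidene-10α-(tert-butyldimethylsilyloxy)-1,8-dimethyldecal-8-en-4α-ol | O4[C@]12CC(C)=C[C@@H](O[Si](C)(C)C(C)(C)C)[C@@]1(C)CC[C@@H](O)[C@@H]2OC4(C)C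
F5 | step 9 | 5β,6β-O-isopropylidene-10α-(tert-butyldimethylsilyloxy)-1,8-dimethyldecal-8-en-4-one | O4[C@]12CC(C)=C[C@@H](O[Si](C)(C)C(C)(C)C)[C@@]1(C)CCC(=O)[C@@H]2OC4(C)C
F6 | step 13 | 4,4-ethylenedioxy-10α-(tert-butyldimethylsilyloxy)-1,8-dimethylhydroazul-8-en-6β-ol | O[C@@H]2CC(C)=C[C@@H](O[Si](C)(C)C(C)(C)C)[C@@]3(C)CCC4(OCCO4)[C@H]23
F7 | step 13 | 6β-hydroxy-10α-(tert-butyldimethylsilyloxy)-1,8-dimethylhydroazul-8-en-4-one | O[C@@H]2CC(C)=C[C@@H](O[Si](C)(C)C(C)(C)C)[C@@]3(C)CCC(=O)[C@H]23
F8 | step 13 | 4α-isopropyl-10α-(tert-butyldimethylsilyloxy)-1,8-dimethylhydroazul-8-ene-4β,6β-diol | O[C@@H]2CC(C)=C[C@@H](O[Si](C)(C)C(C)(C)C)[C@@]3(C)CC[C@@](O)(C(C)C)[C@H]23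
F9 | step 13 | 4β-hydroxy-4α-isopropyl-10α-(tert-butyldimethylsilyloxy)-1,8-dimethylhydroazul-8-en-6-one | O=C2CC(C)=C[C@@H](O[Si](C)(C)C(C)(C)C)[C@@]3(C)CC[C@@](O)(C(C)C)[C@H]23
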